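## Retrosynthetic overview

1. The target comes from a fully silylated 3-formylbenzofuran by one fluoride deprotection; the aldehyde comes from a C3 iodide by iodine–magnesium exchange and DMF.
2. The furan ring is the only ring built (both benzene rings are bought) and is formed last, by iodocyclisation of a diarylalkyne in which an ortho methoxy oxygen of ring A becomes O1. The alkyne comes from a Sonogashira coupling of a ring A alkyne with silylated 4-iodoresorcinol (ring B).
3. The ring A alkyne comes from a dibromoalkene made from the aryl aldehyde (Corey–Fuchs); the dibromoalkene also masks the alkyne while the side chain is built.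
4. The (R)-carbinol comes from a ketoreductase reduction of the isopropenyl ketone, itself made from the allyl group (oxidative cleavage, isopropenyl Grignard addition, oxidation).
5. The allyl group comes from an aromatic Claisen rearrangement of the allyl ether of 2-hydroxy-4,6-dimethoxybenzaldehyde, which fixes the ring A substitution pattern.

Assumption: the ketoreductase is the (R)-selective hit of a commercial enzyme panel (sense and level of induction checked by chiral HPLC and Mosher ester analysis), and the four starting materials are bought.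

Abbreviations: TBS = tert-butyldimethylsilyl, TIPS = triisopropylsilyl, TBSO and TIPSO = the corresponding silyloxy groups. Ring A is the benzo ring of the benzofuran, ring B the 2-aryl ring.

## Route

Step 1
Reactants: 1 2-hydroxy-4,6-dimethoxybenzaldehyde; 2 allyl bromide
Product: 3 2-(allyloxy)-4,6-dimethoxybenzaldehyde
Conditions: K2CO3, DMF, 60 °C
Reagents that add atoms: none
Why: Williamson ether synthesis, in which the phenoxide formed with K2CO3 displaces bromide from the allylic halide in an SN2 reaction.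

Step 2
Reactants: 3 2-(allyloxy)-4,6-dimethoxybenzaldehyde
Product: 5 3-allyl-2-hydroxy-4,6-dimethoxybenzaldehyde, via ortho-dienone 4 (not isolated)
Conditions: PhNEt2, 190 °C
Reagents that add atoms: none
Why: Aromatic Claisen rearrangement, whose [3,3] shift can only reach the one free ortho carbon, so after tautomerisation of 4 the allyl group sits between the hydroxyl and a methoxy group.

Step 3
Reactants: 5 3-allyl-2-hydroxy-4,6-dimethoxybenzaldehyde
Product: 6 3-allyl-4,6-dimethoxy-2-(TIPSO)benzaldehyde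
Conditions: TIPSOTf, 2,6-lutidine, CH2Cl2, 0 °C → rt
Reagents that add atoms: triisopropylsilyl trifluoromethanesulfonate (TIPSOTf), CC(C)[Si](C(C)C)(C(C)C)OS(=O)(=O)C(F)(F)F
Why: Silyl ether formation with a silyl triflate strong enough for the hindered, hydrogen-bonded phenol; the bulky TIPS ether resists migration to the later side-chain alkoxide and is a poor nucleophile in the later iodocyclisation.

Step 4
Reactants: 6 3-allyl-4,6-dimethoxy-2-(TIPSO)benzaldehyde
Product: 7 2-allyl-6-(2,2-dibromovinyl)-3,5-dimethoxyphenyl TIPS ether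
Conditions: CBr4, PPh3, Zn dust, CH2Cl2, rt
Reagents that add atoms: carbon tetrabromide, BrC(Br)(Br)Br
Why: Ramirez dibromo-olefination (first half of the Corey–Fuchs reaction), a Wittig reaction of the ylide Ph3P=CBr2 that turns the aldehyde into a dibromoalkene inert to the oxidation, Grignard and enzyme steps that follow.

Step 5
Reactants: 7 2-allyl-6-(2,2-dibromovinyl)-3,5-dimethoxyphenyl TIPS ether
Product: 9 [3-(2,2-dibromovinyl)-4,6-dimethoxy-2-(TIPSO)phenyl]acetaldehyde, via diol 8 (not isolated)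
Conditions: OsO4 (2 mol%), NaIO4, 2,6-lutidine, dioxane/H2O (3:1), rt
Reagents that add atoms: sodium metaperiodate NaIO4, [Na+].[O-]I(=O)(=O)=O; osmium tetroxide OsO4 (catalytic oxygen carrier), O=[Os](=O)(=O)=O
Why: Lemieux–Johnson oxidation, in which OsO4 dihydroxylates only the monosubstituted allyl alkene (the dibromoalkene is electron-poor) and NaIO4 cleaves diol 8 to the arylacetaldehyde.

Step 6
Reactants: 9 [3-(2,2-dibromovinyl)-4,6-dimethoxy-2-(TIPSO)phenyl]acetaldehyde; 10 isopropenylmagnesium bromide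
Product: 12 rac-1-[3-(2,2-dibromovinyl)-4,6-dimethoxy-2-(TIPSO)phenyl]-3-methylbut-3-en-2-ol, via bromomagnesium alkoxide 11 (not isolated)
Conditions: THF, −78 °C; then H2O
Reagents that add atoms: none
Why: Grignard 1,2-addition at low temperature (limits enolisation and leaves the dibromoalkene alone) gives a racemic carbinol whose configuration does not matter because the next step erases it.

Step 7
Reactants: 12 rac-1-[3-(2,2-dibromovinyl)-4,6-dimethoxy-2-(TIPSO)phenyl]-3-methylbut-3-en-2-ol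
Product: 13 1-[3-(2,2-dibromovinyl)-4,6-dimethoxy-2-(TIPSO)phenyl]-3-methylbut-3-en-2-one
Conditions: Dess–Martin periodinane, CH2Cl2, 0 °C → rt
Reagents that add atoms: none
Why: Dess–Martin oxidation gives the prochiral isopropenyl ketone under near-neutral conditions that spare the aryl silyl ether and the dibromoalkene.

Step 8
Reactants: 13 1-[3-(2,2-dibromovinyl)-4,6-dimethoxy-2-(TIPSO)phenyl]-3-methylbut-3-en-2-one
Product: 14 (2R)-1-[3-(2,2-dibromovinyl)-4,6-dimethoxy-2-(TIPSO)phenyl]-3-methylbut-3-en-2-ol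
Conditions: ketoreductase (NADPH-dependent alcohol dehydrogenase class, (R)-selective panel hit), NADP+ (cat.), iPrOH (10 vol%), DMSO (15 vol%), KH2PO4/K2HPO4 buffer pH 7.0, 30 °C
Reagents that add atoms: none
Why: Enzymatic asymmetric ketone reduction, in which the ketoreductase passes hydride from NADPH (recycled with iPrOH) to one face of the carbonyl only and in a purely 1,2 sense, setting the (R)-carbinol centre.

Step 9
Reactants: 14 (2R)-1-[3-(2,2-dibromovinyl)-4,6-dimethoxy-2-(TIPSO)phenyl]-3-methylbut-3-en-2-ol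
Product: 15 (2R)-2-(TBSO)-1-[3-(2,2-dibromovinyl)-4,6-dimethoxy-2-(TIPSO)phenyl]-3-methylbut-3-ene
Conditions: TBSOTf, 2,6-lutidine, CH2Cl2, −78 → 0 °C
Reagents that add atoms: tert-butyldimethylsilyl trifluoromethanesulfonate (TBSOTf), CC(C)(C)[Si](C)(C)OS(=O)(=O)C(F)(F)F
Why: Silyl ether formation at oxygen with a hindered base does not touch the C–O stereocentre and protects the carbinol from the organolithium and organomagnesium steps ahead.

Step 10
Reactants: 15 (2R)-2-(TBSO)-1-[3-(2,2-dibromovinyl)-4,6-dimethoxy-2-(TIPSO)phenyl]-3-methylbut-3-ene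
Product: 17 (2R)-2-(TBSO)-1-[3-ethynyl-4,6-dimethoxy-2-(TIPSO)phenyl]-3-methylbut-3-ene, via lithium acetylide 16 (not isolated)
Conditions: n-BuLi (2.2 equiv), THF, −78 °C; then H2O
Reagents that add atoms: none
Why: Second half of the Corey–Fuchs reaction, where bromine–lithium exchange, Fritsch–Buttenberg–Wiechell rearrangement and deprotonation give acetylide 16, which is protonated on work-up.

Step 11
Reactants: 18 4-iodoresorcinol
Product: 19 2,4-bis(TBSO)-1-iodobenzene
Conditions: TBSCl, imidazole, DMF, rt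
Reagents that add atoms: tert-butyldimethylsilyl chloride (TBSCl), CC(C)(C)[Si](C)(C)Cl
Why: Imidazole-promoted silylation of both phenols gives a ring B partner whose protecting groups leave together with the others in the last step.

Step 12
Reactants: 17 (2R)-2-(TBSO)-1-[3-ethynyl-4,6-dimethoxy-2-(TIPSO)phenyl]-3-methylbut-3-ene; 19 2,4-bis(TBSO)-1-iodobenzene
Product: 20 2,4-bis(TBSO)-1-({3-[(2R)-2-(TBSO)-3-methylbut-3-en-1-yl]-4,6-dimethoxy-2-(TIPSO)phenyl}ethynyl)benzene
Conditions: PdCl2(PPh3)2 (3 mol%), CuI (5 mol%), Et3N/THF, 50 °C, degassed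
Reagents that add atoms: none
Why: Sonogashira coupling joins the terminal alkyne to the aryl iodide under mild amine conditions that all four silyl ethers and the alkene tolerate.

Step 13
Reactants: 20 2,4-bis(TBSO)-1-({3-[(2R)-2-(TBSO)-3-methylbut-3-en-1-yl]-4,6-dimethoxy-2-(TIPSO)phenyl}ethynyl)benzene
Product: 21 2-[2,4-bis(TBSO)phenyl]-5-[(2R)-2-(TBSO)-3-methylbut-3-en-1-yl]-3-iodo-6-methoxy-4-(TIPSO)-1-benzofuran
Conditions: I2 (1.2 equiv), NaHCO3, CH2Cl2, 0 °C → rt, dark
Reagents that add atoms: iodine, [I][I]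
Why: Larock-type electrophilic iodocyclisation, in which iodine activates the alkyne, the ortho methoxy oxygen (a far better donor than the two flanking silyl ether oxygens) closes the furan ring 5-endo-dig and iodide takes the methyl group off the oxonium ion, while the isolated alkene has no competent internal nucleophile.

Step 14
Reactants: 21 2-[2,4-bis(TBSO)phenyl]-5-[(2R)-2-(TBSO)-3-methylbut-3-en-1-yl]-3-iodo-6-methoxy-4-(TIPSO)-1-benzofuran
Product: 24 2-[2,4-bis(TBSO)phenyl]-5-[(2R)-2-(TBSO)-3-methylbut-3-en-1-yl]-6-methoxy-4-(TIPSO)-1-benzofuran-3-carbaldehyde, via arylmagnesium chloride 22 (not isolated), via magnesium hemiaminal 23 (not isolated)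
Conditions: iPrMgCl·LiCl (1.3 equiv), THF, −30 °C; DMF, −30 → 0 °C; then H2O
Reagents that add atoms: N,N-dimethylformamide, CN(C)C=O
Why: Iodine–magnesium exchange with the turbo-Grignard reagent followed by Bouveault formylation with DMF, where the magnesium counter-ion and low temperature suppress ring-opening of the 3-metallated benzofuran and silyl migration.

Step 15
Reactants: 24 2-[2,4-bis(TBSO)phenyl]-5-[(2R)-2-(TBSO)-3-methylbut-3-en-1-yl]-6-methoxy-4-(TIPSO)-1-benzofuran-3-carbaldehyde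
Product: 25 2-(2,4-dihydroxyphenyl)-4-hydroxy-5-[(2R)-2-hydroxy-3-methylbut-3-en-1-yl]-6-methoxy-1-benzofuran-3-carbaldehyde
Conditions: TBAF, AcOH, THF, 0 °C → rt
Reagents that add atoms: none
Why: Fluoride-induced global desilylation, buffered with AcOH so that neither strong acid (which would cyclise the allylic alcohol onto the neighbouring phenol) nor strong base meets the product, frees three phenols and the carbinol without touching the stereocentre.

## Compound list

1 | 2-hydroxy-4,6-dimethoxybenzaldehyde | O=Cc1c(O)cc(OC)cc1OC | starting material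
2 | allyl bromide | C=CCBr | starting material
3 | 2-(allyloxy)-4,6-dimethoxybenzaldehyde | O=Cc1c(OCC=C)cc(OC)cc1OC | intermediate
4 | 5-allyl-2,4-dimethoxy-6-oxocyclohexa-1,3-diene-1-carbaldehyde (ortho-dienone, racemic, not isolated) | O=CC1=C(OC)C=C(OC)C(CC=C)C1=O | intermediate
5 | 3-allyl-2-hydroxy-4,6-dimethoxybenzaldehyde | O=Cc1c(O)c(CC=C)c(OC)cc1OC | intermediate
6 | 3-allyl-4,6-dimethoxy-2-(TIPSO)benzaldehyde | O=Cc1c(O[Si](C(C)C)(C(C)C)C(C)C)c(CC=C)c(OC)cc1OC | intermediate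
7 | 2-allyl-6-(2,2-dibromovinyl)-3,5-dimethoxyphenyl TIPS ether | BrC(Br)=Cc1c(O[Si](C(C)C)(C(C)C)C(C)C)c(CC=C)c(OC)cc1OC | intermediate
8 | 3-[3-(2,2-dibromovinyl)-4,6-dimethoxy-2-(TIPSO)phenyl]propane-1,2-diol (racemic, not isolated) | BrC(Br)=Cc1c(O[Si](C(C)C)(C(C)C)C(C)C)c(CC(O)CO)c(OC)cc1OC | intermediate
9 | [3-(2,2-dibromovinyl)-4,6-dimethoxy-2-(TIPSO)phenyl]acetaldehyde | BrC(Br)=Cc1c(O[Si](C(C)C)(C(C)C)C(C)C)c(CC=O)c(OC)cc1OC | intermediate
10 | isopropenylmagnesium bromide | C=C(C)[Mg]Br | starting material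
11 | bromomagnesium alkoxide of 12 (racemic, not isolated) | BrC(Br)=Cc1c(O[Si](C(C)C)(C(C)C)C(C)C)c(CC(O[Mg]Br)C(C)=C)c(OC)cc1OC | intermediate
12 | rac-1-[3-(2,2-dibromovinyl)-4,6-dimethoxy-2-(TIPSO)phenyl]-3-methylbut-3-en-2-ol | BrC(Br)=Cc1c(O[Si](C(C)C)(C(C)C)C(C)C)c(CC(O)C(C)=C)c(OC)cc1OC | intermediate
13 | 1-[3-(2,2-dibromovinyl)-4,6-dimethoxy-2-(TIPSO)phenyl]-3-methylbut-3-en-2-one | BrC(Br)=Cc1c(O[Si](C(C)C)(C(C)C)C(C)C)c(CC(=O)C(C)=C)c(OC)cc1OC | intermediate
14 | (2R)-1-[3-(2,2-dibromovinyl)-4,6-dimethoxy-2-(TIPSO)phenyl]-3-methylbut-3-en-2-ol | C=C(C)[C@H](O)Cc1c(OC)cc(OC)c(C=C(Br)Br)c1O[Si](C(C)C)(C(C)C)C(C)C | intermediate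
15 | (2R)-2-(TBSO)-1-[3-(2,2-dibromovinyl)-4,6-dimethoxy-2-(TIPSO)phenyl]-3-methylbut-3-ene | C=C(C)[C@H](O[Si](C)(C)C(C)(C)C)Cc1c(OC)cc(OC)c(C=C(Br)Br)c1O[Si](C(C)C)(C(C)C)C(C)C | intermediate
16 | lithium acetylide of 17 (not isolated) | C=C(C)[C@H](O[Si](C)(C)C(C)(C)C)Cc1c(OC)cc(OC)c(C#C[Li])c1O[Si](C(C)C)(C(C)C)C(C)C | intermediate
17 | (2R)-2-(TBSO)-1-[3-ethynyl-4,6-dimethoxy-2-(TIPSO)phenyl]-3-methylbut-3-ene | C=C(C)[C@H](O[Si](C)(C)C(C)(C)C)Cc1c(OC)cc(OC)c(C#C)c1O[Si](C(C)C)(C(C)C)C(C)C | intermediate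
18 | 4-iodoresorcinol (4-iodobenzene-1,3-diol) | Oc1ccc(I)c(O)c1 | starting material
19 | 2,4-bis(TBSO)-1-iodobenzene | CC(C)(C)[Si](C)(C)Oc1ccc(I)c(O[Si](C)(C)C(C)(C)C)c1 | intermediate
20 | 2,4-bis(TBSO)-1-({3-[(2R)-2-(TBSO)-3-methylbut-3-en-1-yl]-4,6-dimethoxy-2-(TIPSO)phenyl}ethynyl)benzene | C=C(C)[C@H](O[Si](C)(C)C(C)(C)C)Cc1c(OC)cc(OC)c(C#Cc2ccc(O[Si](C)(C)C(C)(C)C)cc2O[Si](C)(C)C(C)(C)C)c1O[Si](C(C)C)(C(C)C)C(C)C | intermediate
21 | 2-[2,4-bis(TBSO)phenyl]-5-[(2R)-2-(TBSO)-3-methylbut-3-en-1-yl]-3-iodo-6-methoxy-4-(TIPSO)-1-benzofuran | C=C(C)[C@H](O[Si](C)(C)C(C)(C)C)Cc1c(OC)cc2oc(-c3ccc(O[Si](C)(C)C(C)(C)C)cc3O[Si](C)(C)C(C)(C)C)c(I)c2c1O[Si](C(C)C)(C(C)C)C(C)C | intermediate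
22 | benzofuran-3-ylmagnesium chloride derived from 21 (not isolated) | C=C(C)[C@H](O[Si](C)(C)C(C)(C)C)Cc1c(OC)cc2oc(-c3ccc(O[Si](C)(C)C(C)(C)C)cc3O[Si](C)(C)C(C)(C)C)c([Mg]Cl)c2c1O[Si](C(C)C)(C(C)C)C(C)C | intermediate
23 | chloromagnesium hemiaminal (DMF adduct of 22, not isolated) | C=C(C)[C@H](O[Si](C)(C)C(C)(C)C)Cc1c(OC)cc2oc(-c3ccc(O[Si](C)(C)C(C)(C)C)cc3O[Si](C)(C)C(C)(C)C)c(C(O[Mg]Cl)N(C)C)c2c1O[Si](C(C)C)(C(C)C)C(C)C | intermediate
24 | 2-[2,4-bis(TBSO)phenyl]-5-[(2R)-2-(TBSO)-3-methylbut-3-en-1-yl]-6-methoxy-4-(TIPSO)-1-benzofuran-3-carbaldehyde | C=C(C)[C@H](O[Si](C)(C)C(C)(C)C)Cc1c(OC)cc2oc(-c3ccc(O[Si](C)(C)C(C)(C)C)cc3O[Si](C)(C)C(C)(C)C)c(C=O)c2c1O[Si](C(C)C)(C(C)C)C(C)C | intermediate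
25 | 2-(2,4-dihydroxyphenyl)-4-hydroxy-5-[(2R)-2-hydroxy-3-methylbut-3-en-1-yl]-6-methoxy-1-benzofuran-3-carbaldehyde (CNP0287677.1) | C=C(C)[C@H](O)Cc1c(OC)cc2oc(-c3ccc(O)cc3O)c(C=O)c2c1O | target

## Step count and weak points

Total step count: 15. Longest linear sequence: 14 steps (steps 1–10, then 12–15); step 11 is the one-step branch to the ring B partner 19.

The three steps most likely to fail:

Step 8 (enzymatic reduction). The ketone carries two sizeable groups and a reactive enone, so no panel enzyme may combine activity with high (R)-selectivity, or the enone may degrade in buffer. The fallback sets out from racemic alcohol 12 and returns at 14, skipping steps 7 and 8: a lipase-catalysed kinetic resolution (immobilised Burkholderia cepacia lipase, vinyl acetate, MTBE, 35 °C, stopped a little past half conversion). By the usual empirical size model (arylmethyl large, isopropenyl medium) the enzyme acetylates the (S)-alcohol to the (S)-acetate F1 and leaves the (R)-alcohol 14, which is separated by chromatography. The stereocentre is then set by enantiomer discrimination instead of reduction, at the cost of at most half the material; which enantiomer remains must be checked on 14.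

Step 13 (iodocyclisation). Iodine could engage the isopropenyl group, or a silyl ether oxygen could compete with the methoxy oxygen; the regiochemistry of 21 should be confirmed by HMBC. The fallback sets out from 7 and returns at 21 by closing the furan ring before the isopropenyl carbinol exists. n-BuLi converts 7 through lithium acetylide F2 into the terminal alkyne F3, and Sonogashira coupling with 19 gives diarylalkyne F4. Iodine then cyclises F4, whose only alkene is the much less nucleophilic monosubstituted allyl group, to the 3-iodobenzofuran F5. OsO4/NaIO4 cleaves the allyl group through diol F6 to aldehyde F7. Isopropenylmagnesium bromide 10 adds at −78 °C (the aryl iodide does not exchange with an alkenyl Grignard reagent) through bromomagnesium alkoxide F8 to the racemic alcohol F9, and Dess–Martin oxidation gives enone F10. Ketoreductase reduction in buffer with a toluene or DMSO co-phase gives the (R)-alcohol F11, and TBSOTf silylation returns to 21. The price is an enzymatic reduction on a large, lipophilic substrate.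

Step 14 (formylation). C3 is flanked by the silylated aryl group and the peri TIPS ether, so the exchange may be slow, and the 3-metallated benzofuran can ring-open or take up the neighbouring silyl group. The fallback sets out from 21 and returns at 24 without any carbanion: a palladium-catalysed reductive carbonylation (Pd(PPh3)4 cat., CO 3 atm, Bu3SnH added slowly, THF, 50 °C) gives aldehyde 24 directly. No new compound is formed (entry F0).

## Further compounds

F1 | step 8 | (2S)-1-[3-(2,2-dibromovinyl)-4,6-dimethoxy-2-(TIPSO)phenyl]-3-methylbut-3-en-2-yl acetate | C=C(C)[C@@H](OC(C)=O)Cc1c(OC)cc(OC)c(C=C(Br)Br)c1O[Si](C(C)C)(C(C)C)C(C)C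
F2 | step 13 | lithium [3-allyl-4,6-dimethoxy-2-(TIPSO)phenyl]acetylide | [Li]C#Cc1c(O[Si](C(C)C)(C(C)C)C(C)C)c(CC=C)c(OC)cc1OC
F3 | step 13 | [3-allyl-4,6-dimethoxy-2-(TIPSO)phenyl]acetylene | C#Cc1c(O[Si](C(C)C)(C(C)C)C(C)C)c(CC=C)c(OC)cc1OC
F4 | step 13 | 1-{[3-allyl-4,6-dimethoxy-2-(TIPSO)phenyl]ethynyl}-2,4-bis(TBSO)benzene | C=CCc1c(OC)cc(OC)c(C#Cc2ccc(O[Si](C)(C)C(C)(C)C)cc2O[Si](C)(C)C(C)(C)C)c1O[Si](C(C)C)(C(C)C)C(C)C
F5 | step 13 | 5-allyl-2-[2,4-bis(TBSO)phenyl]-3-iodo-6-methoxy-4-(TIPSO)-1-benzofuran | C=CCc1c(OC)cc2oc(-c3ccc(O[Si](C)(C)C(C)(C)C)cc3O[Si](C)(C)C(C)(C)C)c(I)c2c1O[Si](C(C)C)(C(C)C)C(C)C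
F6 | step 13 | 3-{2-[2,4-bis(TBSO)phenyl]-3-iodo-6-methoxy-4-(TIPSO)-1-benzofuran-5-yl}propane-1,2-diol (racemic) | OCC(O)Cc1c(OC)cc2oc(-c3ccc(O[Si](C)(C)C(C)(C)C)cc3O[Si](C)(C)C(C)(C)C)c(I)c2c1O[Si](C(C)C)(C(C)C)C(C)C
F7 | step 13 | {2-[2,4-bis(TBSO)phenyl]-3-iodo-6-methoxy-4-(TIPSO)-1-benzofuran-5-yl}acetaldehyde | O=CCc1c(OC)cc2oc(-c3ccc(O[Si](C)(C)C(C)(C)C)cc3O[Si](C)(C)C(C)(C)C)c(I)c2c1O[Si](C(C)C)(C(C)C)C(C)C
F8 | step 13 | bromomagnesium alkoxide of F9 (racemic) | C=C(C)C(O[Mg]Br)Cc1c(OC)cc2oc(-c3ccc(O[Si](C)(C)C(C)(C)C)cc3O[Si](C)(C)C(C)(C)C)c(I)c2c1O[Si](C(C)C)(C(C)C)C(C)C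
F9 | step 13 | rac-1-{2-[2,4-bis(TBSO)phenyl]-3-iodo-6-methoxy-4-(TIPSO)-1-benzofuran-5-yl}-3-methylbut-3-en-2-ol | C=C(C)C(O)Cc1c(OC)cc2oc(-c3ccc(O[Si](C)(C)C(C)(C)C)cc3O[Si](C)(C)C(C)(C)C)c(I)c2c1O[Si](C(C)C)(C(C)C)C(C)C
F10 | step 13 | 1-{2-[2,4-bis(TBSO)phenyl]-3-iodo-6-methoxy-4-(TIPSO)-1-benzofuran-5-yl}-3-methylbut-3-en-2-one | C=C(C)C(=O)Cc1c(OC)cc2oc(-c3ccc(O[Si](C)(C)C(C)(C)C)cc3O[Si](C)(C)C(C)(C)C)c(I)c2c1O[Si](C(C)C)(C(C)C)C(C)C
F11 | step 13 | (2R)-1-{2-[2,4-bis(TBSO)phenyl]-3-iodo-6-methoxy-4-(TIPSO)-1-benzofuran-5-yl}-3-methylbut-3-en-2-ol | C=C(C)[C@H](O)Cc1c(OC)cc2oc(-c3ccc(O[Si](C)(C)C(C)(C)C)cc3O[Si](C)(C)C(C)(C)C)c(I)c2c1O[Si](C(C)C)(C(C)C)C(C)C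
F0 | step 14 | none | none
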